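**Retrosynthetic overview**
1. Aspergimarin B (14) ⇒ global hydrogenolysis of the tribenzyl precursor 13 (two aryl benzyl ethers, one benzyl ester).
2. 13 ⇒ ring expansion of benzocyclobutenone 12 by insertion of the C=O of aldehyde 5 into its C(acyl)–CH2 bond (4 → 6; forms C3–C4 and C1–O2, sets 3R).
3. 12 ⇒ aryne/ketene acetal [2+2] on bromide 8 ⇐ hydroquinone. The benzene ring is bought, the cyclobutenone is built first and the δ-lactone is formed last from it.
4. 5 ⇒ linear hydroformylation of ester 4 ⇐ (S)-pent-4-en-2-ol + succinic anhydride (the side-chain S centre comes from the chiral pool).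

Assumption: the facial sense of the new catalyst in step 6 cannot be known in advance; whichever ligand antipode is found to give the 3R lactone is the one used.

**Step 1**
Reactants: 1 (2S)-pent-4-en-2-ol; 2 succinic anhydride
Product: 4 benzyl (2S)-pent-4-en-2-yl butanedioate, via hemisuccinate acid 3 (not isolated)
Conditions: 2 (1.2 equiv), DMAP (10 mol%), K2CO3 (2.2 equiv), DMF, 50 °C; then BnBr (1.3 equiv), rt
Reagents that add atoms: benzyl bromide, BrCc1ccccc1
Why: DMAP-catalysed O-acylation by the anhydride (retention at the carbinol carbon) gives the potassium hemisuccinate, which is O-alkylated in the same pot by BnBr (carboxylate SN2).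

**Step 2**
Reactants: 4 benzyl (2S)-pent-4-en-2-yl butanedioate
Product: 5 benzyl (2S)-6-oxohexan-2-yl butanedioate
Conditions: Rh(acac)(CO)2 (0.5 mol%), BiPhePhos (1.5 mol%), CO/H2 (1:1, 10 bar), PhMe, 60 °C
Reagents that add atoms: carbon monoxide, [C-]#[O+]
Why: Rh/bisphosphite linear-selective hydroformylation of a terminal alkene adds the formyl carbon at the terminus; the ester groups and the stereocentre are untouched.

**Step 3**
Reactants: 6 hydroquinone
Product: 7 1,4-bis(benzyloxy)benzene
Conditions: BnBr (2.3 equiv), K2CO3 (3 equiv), DMF, 60 °C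
Reagents that add atoms: benzyl bromide, BrCc1ccccc1
Why: Double Williamson etherification of the phenoxide is clean and high-yielding.

**Step 4**
Reactants: 7 1,4-bis(benzyloxy)benzene
Product: 8 1,4-bis(benzyloxy)-2-bromobenzene
Conditions: NBS (1.05 equiv), MeCN, 0 °C → rt, dark
Reagents that add atoms: N-bromosuccinimide, O=C1CCC(=O)N1Br
Why: Electrophilic aromatic bromination of the electron-rich hydroquinone diether stops at the monobromide (four equivalent positions, Br deactivates), and the benzyl rings are not activated.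

**Step 5**
Reactants: 8 1,4-bis(benzyloxy)-2-bromobenzene; 9 1,1-dimethoxyethene
Product: 12 2,5-bis(benzyloxy)bicyclo[4.2.0]octa-1,3,5-trien-7-one, via 3,6-bis(benzyloxy)benzyne 10 (not isolated), via benzocyclobutenone dimethyl acetal 11 (not isolated)
Conditions: NaNH2 (3 equiv), 9 (2.5 equiv), THF, 45 °C; then 1 M aq. HCl, THF, rt
Reagents that add atoms: water, O
Why: Dehydrobromination gives the symmetrical 3,6-dialkoxybenzyne, which is trapped by the ketene acetal in a stepwise polar [2+2] (only one regioisomer is possible), and mild acetal hydrolysis unmasks the cyclobutenone.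

**Step 6**
Reactants: 12 2,5-bis(benzyloxy)bicyclo[4.2.0]octa-1,3,5-trien-7-one; 5 benzyl (2S)-6-oxohexan-2-yl butanedioate
Product: 13 benzyl (2S)-5-[(3R)-5,8-bis(benzyloxy)-1-oxo-3,4-dihydro-1H-isochromen-3-yl]pentan-2-yl butanedioate
Conditions: Ni(cod)2 (10 mol%), L* (10 mol%, the enantiomer that delivers 13; free trans-1,3-bis(2-cyclohexyl-6-methylphenyl)-4,5-diphenylimidazolidin-2-ylidene, pre-formed from its HBF4 salt and KOt-Bu and filtered), 12 (1.2 equiv), PhMe, 25 °C, 5 added over 6 h
Reagents that add atoms: none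
Why: Proposed new method: Ni(0)/chiral NHC-catalysed enantioselective insertion of an unactivated aldehyde C=O into the C(acyl)–C(sp3) bond of a benzocyclobutenone (4 → 6 ring expansion), in which Ni(0) adds oxidatively into the strained C7–C8 bond to give an acyl(benzyl)nickelacycle, the η2-bound aldehyde inserts into the Ni–benzyl bond on the face dictated by the C2-symmetric NHC (this sets 3R under catalyst control, the side-chain centre being remote), and acyl–O reductive elimination from the acyl–Ni–alkoxide closes the lactone and returns Ni(0); the closest known reaction types are Ni- and Rh-catalysed "cut-and-sew" insertions of alkynes, dienes, alkenes and C=N bonds into benzocyclobutenones, Ni(0)/NHC ester-forming reductive elimination in Tishchenko-type couplings, and chiral-NHC/Ni enantiofacial control in aldehyde couplings.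

**Step 7**
Reactants: 13 benzyl (2S)-5-[(3R)-5,8-bis(benzyloxy)-1-oxo-3,4-dihydro-1H-isochromen-3-yl]pentan-2-yl butanedioate
Product: 14 Aspergimarin B
Conditions: H2 (1 atm), 10% Pd/C, EtOAc, rt; filtered and concentrated under argon
Reagents that add atoms: none
Why: Hydrogenolysis removes both aryl benzyl ethers and the benzyl ester in one operation, while the lactone C3–O bond (homobenzylic), the secondary ester and both stereocentres are inert.

**Compound list**
1 | (2S)-pent-4-en-2-ol | C[C@@H](CC=C)O | starting material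
2 | succinic anhydride (oxolane-2,5-dione) | O=C1CCC(=O)O1 | starting material
3 | 4-oxo-4-{[(2S)-pent-4-en-2-yl]oxy}butanoic acid (present as its potassium salt) | C[C@@H](CC=C)OC(=O)CCC(=O)O | intermediate
4 | benzyl (2S)-pent-4-en-2-yl butanedioate | C[C@@H](CC=C)OC(=O)CCC(=O)OCc1ccccc1 | intermediate
5 | benzyl (2S)-6-oxohexan-2-yl butanedioate | C[C@@H](CCCC=O)OC(=O)CCC(=O)OCc1ccccc1 | intermediate
6 | hydroquinone (benzene-1,4-diol) | Oc1ccc(O)cc1 | starting material
7 | 1,4-bis(benzyloxy)benzene | c1ccc(COc2ccc(OCc3ccccc3)cc2)cc1 | intermediate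
8 | 1,4-bis(benzyloxy)-2-bromobenzene | Brc1cc(OCc2ccccc2)ccc1OCc1ccccc1 | intermediate
9 | 1,1-dimethoxyethene | C=C(OC)OC | starting material
10 | 3,6-bis(benzyloxy)benzyne | O(Cc1ccccc1)C1=CC=C(OCc2ccccc2)C#C1 | intermediate
11 | 2,5-bis(benzyloxy)-7,7-dimethoxybicyclo[4.2.0]octa-1,3,5-triene | COC1(OC)Cc2c(OCc3ccccc3)ccc(OCc3ccccc3)c21 | intermediate
12 | 2,5-bis(benzyloxy)bicyclo[4.2.0]octa-1,3,5-trien-7-one | O=C1Cc2c(OCc3ccccc3)ccc(OCc3ccccc3)c21 | intermediate
13 | benzyl (2S)-5-[(3R)-5,8-bis(benzyloxy)-1-oxo-3,4-dihydro-1H-isochromen-3-yl]pentan-2-yl butanedioate | C[C@@H](CCC[C@@H]1Cc2c(OCc3ccccc3)ccc(OCc3ccccc3)c2C(=O)O1)OC(=O)CCC(=O)OCc1ccccc1 | intermediate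
14 | Aspergimarin B, 4-{[(2S)-5-[(3R)-5,8-dihydroxy-1-oxo-3,4-dihydro-1H-isochromen-3-yl]pentan-2-yl]oxy}-4-oxobutanoic acid | C[C@@H](CCC[C@@H]1Cc2c(O)ccc(O)c2C(=O)O1)OC(=O)CCC(=O)O | target

**Step count and risks**
Total steps: 7. Longest linear sequence: 5 (6 → 7 → 8 → 12 → 13 → 14).

Steps most likely to fail:

Step 6 (the proposed ring expansion). Risks are Ni-mediated Tishchenko dimerisation or decarbonylation of aldehyde 5, cleavage of the wrong C–C bond, and low facial selectivity. The fallback uses known chemistry, sets out from 5 and 8, and returns at 13. Aldehyde 5 is treated with trimethylsulfonium iodide/KHMDS (THF, −10 °C) to give the terminal epoxide benzyl (2S)-5-(oxiran-2-yl)pentan-2-yl butanedioate F1 (about 1:1 at the oxirane carbon). Hydrolytic kinetic resolution with (R,R)-(salen)Co(III)OAc and 0.55 equiv of water leaves benzyl (2S)-5-[(2R)-oxiran-2-yl]pentan-2-yl butanedioate F2. The 2S-oxirane epimer is converted into benzyl (2S,6S)-6,7-dihydroxyheptan-2-yl butanedioate F3, which is removed by chromatography. In parallel, bromide 8 is lithiated between Br and OBn (LDA, THF, −78 °C) and quenched with methyl chloroformate to give methyl 3,6-bis(benzyloxy)-2-bromobenzoate F4. Br/Mg exchange on F4 (i-PrMgCl·LiCl, THF, −30 °C) followed by CuI (10 mol%) and F2 opens the epoxide at its CH2 with retention at the carbinol carbon. The resulting alkoxide closes onto the ortho ester (warm to rt, then cat. TsOH) to give 13, with 3R fixed by the epoxide.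

Step 5 (aryne [2+2] and hydrolysis). Risks are amide addition to the aryne, attack of NaNH2 on the benzyl ethers and a moderate yield. The fallback avoids the aryne, sets out from 8 and returns at 12. Lithiation of 8 (LDA, THF, −78 °C) and a DMF quench give 3,6-bis(benzyloxy)-2-bromobenzaldehyde F5. Corey–Chaykovsky methylenation (Me3S+ I−, NaH, DMSO/THF) gives racemic 2-[3,6-bis(benzyloxy)-2-bromophenyl]oxirane F6. Br/Li exchange with n-BuLi in the presence of MgBr2·OEt2 (THF, −78 °C → rt) triggers a Parham-type 4-exo opening of the epoxide at its CH2 to give racemic 2,5-bis(benzyloxy)bicyclo[4.2.0]octa-1,3,5-trien-7-ol F7. Dess–Martin oxidation of F7 then gives 12.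

Step 2 (hydroformylation). Risks are branched aldehyde and alkene isomerisation towards the allylic ester. The fallback sets out from 4 and returns at 5. Cross-metathesis of 4 with acrolein (Hoveyda–Grubbs II, 3 mol%, CH2Cl2, 40 °C) gives benzyl (2S,4E)-6-oxohex-4-en-2-yl butanedioate F8. Chemoselective conjugate reduction of F8 with Hantzsch ester and catalytic dibenzylammonium trifluoroacetate (THF, rt) gives 5.

**Further compounds**
F1 | step 6 | benzyl (2S)-5-(oxiran-2-yl)pentan-2-yl butanedioate (epimers at the oxirane carbon) | C[C@@H](CCCC1CO1)OC(=O)CCC(=O)OCc1ccccc1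
F2 | step 6 | benzyl (2S)-5-[(2R)-oxiran-2-yl]pentan-2-yl butanedioate | C[C@@H](CCC[C@@H]1CO1)OC(=O)CCC(=O)OCc1ccccc1
F3 | step 6 | benzyl (2S,6S)-6,7-dihydroxyheptan-2-yl butanedioate | C[C@@H](CCC[C@H](O)CO)OC(=O)CCC(=O)OCc1ccccc1
F4 | step 6 | methyl 3,6-bis(benzyloxy)-2-bromobenzoate | COC(=O)c1c(Br)c(OCc2ccccc2)ccc1OCc1ccccc1
F5 | step 5 | 3,6-bis(benzyloxy)-2-bromobenzaldehyde | O=Cc1c(Br)c(OCc2ccccc2)ccc1OCc1ccccc1
F6 | step 5 | 2-[3,6-bis(benzyloxy)-2-bromophenyl]oxirane (racemic) | Brc1c(C2CO2)c(OCc3ccccc3)ccc1OCc1ccccc1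
F7 | step 5 | 2,5-bis(benzyloxy)bicyclo[4.2.0]octa-1,3,5-trien-7-ol (racemic) | OC1Cc2c(OCc3ccccc3)ccc(OCc3ccccc3)c21
F8 | step 2 | benzyl (2S,4E)-6-oxohex-4-en-2-yl butanedioate | C[C@@H](C/C=C/C=O)OC(=O)CCC(=O)OCc1ccccc1
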